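**Retrosynthetic overview**

1. 24 ⇐ 23 by epoxidation of the cis C-3/C-4 olefin (last ring) ⇐ diol 21 by C-8 acylation ⇐ ketone 16 by C-10 methylation, hydroxyl-directed hydrogenation of C-6/C-7 and inversion of C-8 (oxidation, then reduction to the axial alcohol).
2. 16 ⇐ enol pivalate 15 ⇐ acyclic trienyne pivalate 13: one gold-catalysed (4+3) operation makes C-1/C-5 and C-8/C-9 and so closes the five- and the seven-membered carbocycle at once; C-1 is left trigonal and is set afterwards by equilibration (trans fusion).
3. Enabling feature: the cycloheptane carries oxygen on C-10 (between C-9H2 and the fusion carbon C-1), oxygen on C-8 and, across the ring, the C-6/C-7 bond. This is the pattern of a cyclohepta-1,4-diene built from a 2-oxyallyl unit C-9/C-10/C-1 and a 1-oxy diene C-5 to C-8. C-2/C-3/C-4 of the cyclopentane, with the cis trisubstituted C-3/C-4 olefin that later becomes the oxirane, are the rigid three-atom tether between C-1 and C-5.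
4. 13 ⇐ Suzuki–Miyaura union (C-4/C-5) of (Z)-vinyl iodide 7 (from propargyl pivalate 2 and (Z)-allylic bromide 6) with (1E,3E)-dienylboronate 12 (from acetal 8 by formylation, O-alkylation and boryl-olefination).
5. Order of ring formation: cyclopentene and cycloheptadiene together (step 9), oxirane last (step 17).

Key step: step 9

Remark: guaiane locants are used throughout, also for the carbons of the acyclic precursors (C-1/C-5 ring fusion, methyl on C-4 and C-10, isopropyl on C-7, "14-nor" where the C-10 methyl is absent); β is the face of H-5, α the opposite face; in step 9 whichever antipode of the gold catalyst gives (5R,8S)-15 is used.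

**Route**

Step 1
Reactants: 1 prop-2-yn-1-ol
Product: 2 prop-2-yn-1-yl pivalate
Conditions: PivCl, Et3N, DMAP (cat.), CH2Cl2, 0 °C
Reagents that add atoms: pivaloyl chloride CC(C)(C)C(Cl)=O
Why: DMAP-catalysed O-acylation of the primary alcohol installs the pivaloyloxy group that later migrates onto C-10.

Step 2
Reactants: 3 but-2-yn-1-ol
Product: 5 (Z)-3-iodobut-2-en-1-ol, via cyclic sodium alkenylalanate 4 (not isolated)
Conditions: NaAlH2(OCH2CH2OMe)2, Et2O, 0 °C; then I2, THF, −78 °C
Reagents that add atoms: iodine II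
Why: Hydroxyl-directed trans-hydroalumination of the propargylic alcohol places aluminium on the distal carbon inside a five-membered alanate, and iodinolysis with retention gives the (Z)-vinyl iodide in which the future C-2 and C-5 substituents are cis.

Step 3
Reactants: 5 (Z)-3-iodobut-2-en-1-ol
Product: 6 (Z)-1-bromo-3-iodobut-2-ene
Conditions: CBr4, PPh3, CH2Cl2, 0 °C
Reagents that add atoms: tetrabromomethane BrC(Br)(Br)Br
Why: Appel reaction, in which bromide displaces the oxyphosphonium ion at the primary allylic carbon without touching the vinyl iodide or its geometry.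

Step 4
Reactants: 2 prop-2-yn-1-yl pivalate; 6 (Z)-1-bromo-3-iodobut-2-ene
Product: 7 (Z)-6-iodohept-5-en-2-yn-1-yl pivalate
Conditions: CuI (10 mol%), Bu4NI (10 mol%), K2CO3, DMF, 25 °C
Reagents that add atoms: none
Why: Copper-catalysed SN2 alkylation of the copper acetylide formed in situ with the primary allylic bromide (skipped-enyne synthesis) joins C-1 to C-2, the vinyl iodide being inert to copper acetylides at this temperature.

Step 5
Reactants: 8 1,1-diethoxy-3-methylbutane
Product: 9 (E)-3-(dimethylamino)-2-(propan-2-yl)prop-2-enal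
Conditions: POCl3, DMF, 0 to 70 °C; then aqueous K2CO3
Reagents that add atoms: N,N-dimethylformamide CN(C)C=O; water O
Why: Vilsmeier–Haack formylation of the enol ether formed in situ from the acetal, followed by basic hydrolysis, gives the vinylogous formamide in its thermodynamically preferred (E)-form.

Step 6
Reactants: 9 (E)-3-(dimethylamino)-2-(propan-2-yl)prop-2-enal
Product: 11 (E)-3-[(4-methoxybenzyl)oxy]-2-(propan-2-yl)prop-2-enal, via sodium malonaldehyde enolate 10 (not isolated)
Conditions: NaOH, H2O, 70 °C, then evaporation; 4-methoxybenzyl chloride, DMF, 25 °C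
Reagents that add atoms: sodium hydroxide [Na+].[OH-]; 4-methoxybenzyl chloride COc1ccc(CCl)cc1
Why: Addition–elimination hydrolysis of the vinylogous amide gives the malonaldehyde enolate, whose O-alkylation (C-alkylation would create a hindered quaternary centre) gives the push–pull β-alkoxy enal, which equilibrates to the (E)-isomer with the alkoxy group trans to the formyl group.

Step 7
Reactants: 11 (E)-3-[(4-methoxybenzyl)oxy]-2-(propan-2-yl)prop-2-enal
Product: 12 2-[(1E,3E)-4-[(4-methoxybenzyl)oxy]-3-(propan-2-yl)buta-1,3-dien-1-yl]-4,4,5,5-tetramethyl-1,3,2-dioxaborolane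
Conditions: Cl2CHBpin, CrCl2, LiI, THF, 25 °C
Reagents that add atoms: 2-(dichloromethyl)-4,4,5,5-tetramethyl-1,3,2-dioxaborolane ClC(Cl)B1OC(C)(C)C(C)(C)O1
Why: Takai–Utimoto olefination, in which the geminal dichromium species formed from the dihalomethylboronate and CrCl2 adds to the aldehyde and eliminates to the (E)-alkenylboronate, leaving the enol ether geometry intact.

Step 8
Reactants: 7 (Z)-6-iodohept-5-en-2-yn-1-yl pivalate; 12 2-[(1E,3E)-4-[(4-methoxybenzyl)oxy]-3-(propan-2-yl)buta-1,3-dien-1-yl]-4,4,5,5-tetramethyl-1,3,2-dioxaborolane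
Product: 13 (5Z,7E,9E)-10-[(4-methoxybenzyl)oxy]-6-methyl-9-(propan-2-yl)deca-5,7,9-trien-2-yn-1-yl pivalate
Conditions: PdCl2(dppf) (5 mol%), K3PO4, THF/H2O (10:1), 25 °C
Reagents that add atoms: none
Why: Suzuki–Miyaura cross-coupling (oxidative addition of the vinyl iodide to zerovalent palladium, transmetalation, reductive elimination) joins C-4 to C-5 with retention of all olefin geometries and gives the (3Z,5E,7E)-trienyl ether in guaiane locants.

Step 9
Reactants: 13 (5Z,7E,9E)-10-[(4-methoxybenzyl)oxy]-6-methyl-9-(propan-2-yl)deca-5,7,9-trien-2-yn-1-yl pivalate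
Product: 15 (5R,8S)-8-[(4-methoxybenzyl)oxy]-14-norguaia-1(10),3,6-trien-10-yl pivalate, via allenyl pivalate 14 (not isolated)
Conditions: LAuCl (5 mol%, the one antipode that gives the (5R,8S) product; L = binaphthyl-2,2'-diyl N,N-bis(1-phenylethyl)phosphoramidite, diastereomer with both benzylic centres unlike the axis in configuration), AgSbF6 (5 mol%), 4 Å molecular sieves, CH2Cl2, −20 °C
Reagents that add atoms: none
Why: Proposed new method: the cationic monovalent gold catalyst is expected to isomerise the propargylic pivalate by 3,3-acyloxy shift to allenyl pivalate 14, whose gold-bound 1-acyloxyallyl cation (C-1/C-10/C-9) adds through its termini to C-5 and C-8 of the s-cis dienyl ether, after which the gold carbene on C-10 is quenched by 1,2-return of the pivaloyloxy group from C-1, giving the C-1/C-10 enol ester and freeing the catalyst (the alternative sequence of 1,2-acyloxy shift, cyclopropanation of C-5/C-6 and divinylcyclopropane Cope rearrangement would lead to the same product). The closest known reaction types are the gold-catalysed 3,3-rearrangement of propargylic carboxylates to acyloxyallenes and the gold-catalysed intramolecular (4+3) cycloaddition of allenes with tethered 1,3-dienes, which phosphoramidite–gold complexes make enantioselective; new is their union on a primary propargylic ester with acyloxy return as the terminating event. The five-membered ring closes by bond formation between the allyl terminus C-1 and the diene terminus C-5 (5-exo with respect to the diene, the cis C-3/C-4 olefin holding both ends together), and the seven-membered ring by the C-9/C-8 bond of the (4+3) addition across the diene. C-5 and C-8 are the new stereocentres: their relative configuration (H-5 and H-8 cis) follows from suprafacial addition to the (5E,7E)-diene and their absolute configuration from the chiral phosphoramidite on gold, while C-1 stays trigonal and is set in step 10. The step needs seven-ring closure in preference to the six-ring (4+2) and five-ring (3+2) collapse known for such intermediates, which the C-7 isopropyl group (s-cis diene), the donor oxygen on C-8 and the fast intramolecular acyloxy return should secure.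

Step 10
Reactants: 15 (5R,8S)-8-[(4-methoxybenzyl)oxy]-14-norguaia-1(10),3,6-trien-10-yl pivalate
Product: 16 (1R,5S,8S)-8-[(4-methoxybenzyl)oxy]-14-norguaia-3,6-dien-10-one
Conditions: K2CO3 (0.5 equiv), MeOH, 0 to 25 °C
Reagents that add atoms: none
Why: Base-mediated methanolysis of the enol ester (transesterification) liberates the C-10 ketone, and reversible enolisation toward C-1 under the same conditions sets C-1 under thermodynamic control in favour of the trans-fused hydroazulenone (H-1 α, anti to H-5), in which both ring-fusion bonds are equatorial on the seven-membered ring.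

Step 11
Reactants: 16 (1R,5S,8S)-8-[(4-methoxybenzyl)oxy]-14-norguaia-3,6-dien-10-one
Product: 17 (1R,5S,8S,10S)-8-[(4-methoxybenzyl)oxy]guaia-3,6-dien-10-ol
Conditions: MeTi(OiPr)3 (3 equiv), Et2O, 0 to 25 °C
Reagents that add atoms: methyltitanium triisopropoxide C[Ti](OC(C)C)(OC(C)C)OC(C)C
Why: 1,2-Addition of the non-basic organotitanium reagent, which prefers the equatorial trajectory on cycloalkanones, should deliver methyl to the α-face of the C-10 carbonyl (the β-face is flanked by the pseudo-axial H-5 and H-8) and give the 10β-hydroxy-10α-methyl carbinol without enolisation or β-elimination of the C-8 ether.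

Step 12
Reactants: 17 (1R,5S,8S,10S)-8-[(4-methoxybenzyl)oxy]guaia-3,6-dien-10-ol
Product: 18 (1R,5S,8S,10S)-guaia-3,6-diene-8,10-diol
Conditions: DDQ, CH2Cl2/pH 7 phosphate buffer (10:1), 0 °C
Reagents that add atoms: none
Why: Oxidative cleavage of the 4-methoxybenzyl ether by DDQ (hydride abstraction, then hydrolysis of the oxocarbenium ion) frees the allylic 8α-hydroxyl without touching the olefins or the tertiary alcohol.

Step 13
Reactants: 18 (1R,5S,8S,10S)-guaia-3,6-diene-8,10-diol
Product: 19 (1R,5S,7R,8S,10S)-guai-3-ene-8,10-diol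
Conditions: [Rh(nbd)(dppb)]BF4 (5 mol%), H2 (50 bar), CH2Cl2, 25 °C
Reagents that add atoms: none
Why: Hydroxyl-directed hydrogenation, in which the cationic rhodium catalyst binds the allylic 8α-hydroxyl and delivers hydrogen to the α-face of C-6/C-7, sets C-7 (7α-H, isopropyl trans to the hydroxyl) and leaves the unfunctionalised C-3/C-4 olefin untouched.

Step 14
Reactants: 19 (1R,5S,7R,8S,10S)-guai-3-ene-8,10-diol
Product: 20 (1R,5S,7R,10S)-10-hydroxyguai-3-en-8-one
Conditions: Dess–Martin periodinane, CH2Cl2, 0 to 25 °C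
Reagents that add atoms: none
Why: Dess–Martin oxidation converts the secondary C-8 alcohol into the ketone under neutral conditions that leave the tertiary alcohol, the olefin and the epimerisable C-7 centre untouched.

Step 15
Reactants: 20 (1R,5S,7R,10S)-10-hydroxyguai-3-en-8-one
Product: 21 (1R,5S,7R,8R,10S)-guai-3-ene-8,10-diol
Conditions: LiBH(s-Bu)3 (2.5 equiv), THF, −78 °C
Reagents that add atoms: none
Why: Bulky-hydride reduction attacks the C-8 ketone on the equatorial trajectory from the α-face, away from the β-oriented alkoxide on C-10, and gives the axial 8β-alcohol cis to the isopropyl group and syn to the C-10 hydroxyl.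

Step 16
Reactants: 21 (1R,5S,7R,8R,10S)-guai-3-ene-8,10-diol; 22 3,4-dimethoxybenzoyl chloride
Product: 23 (1R,5S,7R,8R,10S)-10-hydroxyguai-3-en-8-yl 3,4-dimethoxybenzoate
Conditions: Et3N, DMAP, CH2Cl2, 25 to 40 °C
Reagents that add atoms: none
Why: DMAP-catalysed acylation (nucleophilic catalysis) esterifies the secondary 8β-hydroxyl selectively, the tertiary C-10 hydroxyl being inert under these conditions.

Step 17
Reactants: 23 (1R,5S,7R,8R,10S)-10-hydroxyguai-3-en-8-yl 3,4-dimethoxybenzoate
Product: 24 (1R,3R,4S,5S,7R,8R,10S)-3,4-epoxy-10-hydroxyguaian-8-yl 3,4-dimethoxybenzoate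
Conditions: m-CPBA, NaHCO3, CH2Cl2, 0 °C
Reagents that add atoms: 3-chloroperoxybenzoic acid OOC(=O)c1cccc(Cl)c1
Why: Prilezhaev epoxidation of the only remaining olefin; the trans ring fusion locks the cyclopentene as an envelope with C-1 as the flap on the α-side, so attack on the α-face is staggered with respect to the pseudo-axial allylic C–H bonds on C-2 and C-5 (torsional steering) and should give the 3α,4α-epoxide, cis to H-1 and trans to H-5.

**Compound list**

1 | prop-2-yn-1-ol | C#CCO | starting material
2 | prop-2-yn-1-yl pivalate | CC(C)(C)C(=O)OCC#C | intermediate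
3 | but-2-yn-1-ol | CC#CCO | starting material
4 | cyclic sodium alkenylalanate, sodium 2,2-bis(2-methoxyethoxy)-3-methyl-2,5-dihydro-1,2-oxaluminol-2-uide | [Na+].CC1=CCO[Al-]1(OCCOC)OCCOC | intermediate
5 | (Z)-3-iodobut-2-en-1-ol | OC/C=C(C)\I | intermediate
6 | (Z)-1-bromo-3-iodobut-2-ene | BrC/C=C(C)\I | intermediate
7 | (Z)-6-iodohept-5-en-2-yn-1-yl pivalate | CC(C)(C)C(=O)OCC#CC/C=C(C)\I | intermediate
8 | 1,1-diethoxy-3-methylbutane | CCOC(CC(C)C)OCC | starting material
9 | (E)-3-(dimethylamino)-2-(propan-2-yl)prop-2-enal | CN(C)/C=C(/C=O)C(C)C | intermediate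
10 | sodium (E)-2-formyl-3-methylbut-1-en-1-olate | [Na+].[O-]/C=C(/C=O)C(C)C | intermediate
11 | (E)-3-[(4-methoxybenzyl)oxy]-2-(propan-2-yl)prop-2-enal | O=C/C(C(C)C)=C/OCc1ccc(OC)cc1 | intermediate
12 | 2-[(1E,3E)-4-[(4-methoxybenzyl)oxy]-3-(propan-2-yl)buta-1,3-dien-1-yl]-4,4,5,5-tetramethyl-1,3,2-dioxaborolane | CC1(C)OB(/C=C/C(C(C)C)=C/OCc2ccc(OC)cc2)OC1(C)C | intermediate
13 | (5Z,7E,9E)-10-[(4-methoxybenzyl)oxy]-6-methyl-9-(propan-2-yl)deca-5,7,9-trien-2-yn-1-yl pivalate | CC(C)(C)C(=O)OCC#CC/C=C(C)\C=C\C(C(C)C)=C\OCc1ccc(OC)cc1 | intermediate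
14 | (5Z,7E,9E)-10-[(4-methoxybenzyl)oxy]-6-methyl-9-(propan-2-yl)deca-1,2,5,7,9-pentaen-3-yl pivalate | CC(C)(C)C(=O)OC(=C=C)C/C=C(C)\C=C\C(C(C)C)=C\OCc1ccc(OC)cc1 | intermediate
15 | (5R,8S)-8-[(4-methoxybenzyl)oxy]-14-norguaia-1(10),3,6-trien-10-yl pivalate | COc1ccc(CO[C@H]2CC(OC(=O)C(C)(C)C)=C3CC=C(C)[C@H]3C=C2C(C)C)cc1 | intermediate
16 | (1R,5S,8S)-8-[(4-methoxybenzyl)oxy]-14-norguaia-3,6-dien-10-one | COc1ccc(CO[C@H]2CC(=O)[C@@H]3CC=C(C)[C@H]3C=C2C(C)C)cc1 | intermediate
17 | (1R,5S,8S,10S)-8-[(4-methoxybenzyl)oxy]guaia-3,6-dien-10-ol | COc1ccc(CO[C@H]2C[C@](C)(O)[C@@H]3CC=C(C)[C@H]3C=C2C(C)C)cc1 | intermediate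
18 | (1R,5S,8S,10S)-guaia-3,6-diene-8,10-diol | O[C@H]1C[C@](C)(O)[C@@H]2CC=C(C)[C@H]2C=C1C(C)C | intermediate
19 | (1R,5S,7R,8S,10S)-guai-3-ene-8,10-diol | O[C@H]1C[C@](C)(O)[C@@H]2CC=C(C)[C@H]2C[C@@H]1C(C)C | intermediate
20 | (1R,5S,7R,10S)-10-hydroxyguai-3-en-8-one | O=C1C[C@](C)(O)[C@@H]2CC=C(C)[C@H]2C[C@@H]1C(C)C | intermediate
21 | (1R,5S,7R,8R,10S)-guai-3-ene-8,10-diol | O[C@@H]1C[C@](C)(O)[C@@H]2CC=C(C)[C@H]2C[C@@H]1C(C)C | intermediate
22 | 3,4-dimethoxybenzoyl chloride | COc1ccc(C(Cl)=O)cc1OC | starting material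
23 | (1R,5S,7R,8R,10S)-10-hydroxyguai-3-en-8-yl 3,4-dimethoxybenzoate | COc1ccc(C(=O)O[C@@H]2C[C@](C)(O)[C@@H]3CC=C(C)[C@H]3C[C@@H]2C(C)C)cc1OC | intermediate
24 | (1R,3R,4S,5S,7R,8R,10S)-3,4-epoxy-10-hydroxyguaian-8-yl 3,4-dimethoxybenzoate | COc1ccc(C(=O)O[C@@H]2C[C@](C)(O)[C@@H]3C[C@H]4O[C@@]4(C)[C@H]3C[C@@H]2C(C)C)cc1OC | target

**Step count and risks**

Total step count: 17. Longest linear sequence: 13 steps (steps 5 to 17 from acetal 8; equally steps 2 to 4 and 8 to 17 from but-2-yn-1-ol 3).

Steps most likely to fail: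

Step 9 (proposed new method). The gold-bound intermediates may collapse to six- or five-membered rings ((4+2) or (3+2) closure) instead of the seven-membered ring, the 4-methoxybenzyl group may be lost from an oxocarbenium-type intermediate, or the ligand may discriminate the diene faces poorly. The fallback uses known chemistry, sets out from bromide 6 and boronate 12 and comes back at 18. C-Alkylation of 3-chloropentane-2,4-dione with 6 (K2CO3, acetone) would give 3-chloro-3-[(2Z)-3-iodobut-2-en-1-yl]pentane-2,4-dione F1, and mild deacetylation (K2CO3, MeOH, 0 °C) the α-chloro ketone (Z)-3-chloro-6-iodohept-5-en-2-one F2. Suzuki–Miyaura coupling of F2 with 12 (PdCl2(dppf), K3PO4) would give the chloro ketone triene (5Z,7E,9E)-3-chloro-10-[(4-methoxybenzyl)oxy]-6-methyl-9-(propan-2-yl)deca-5,7,9-trien-2-one F3. Its oxyallyl cation, generated with Et3N in CF3CH2OH, should undergo the established intramolecular (4+3) cycloaddition of α-halo-ketone-derived oxyallyl cations with a tethered diene. After equilibration of the ring fusion (K2CO3, MeOH) this would give racemic hydroazulenone, that is 16 together with its enantiomer ent-16 F4. The conditions of steps 11 and 12 would carry this material on to racemic 17 (with ent-17 F5) and racemic 18 (with ent-18 F6). Lipase-catalysed acylation (Candida antarctica lipase B, vinyl acetate) is then expected to acetylate the (8R)-alcohol F6 to the acetate of ent-18 F7 and to leave the (8S)-alcohol 18, which rejoins the route.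

Step 11. Methyl transfer to the C-10 carbonyl may show poor facial selectivity, or the addition may be sluggish and give way to enolisation and β-elimination of the C-8 ether. The fallback sets out from 16 and comes back at 17. Corey–Chaykovsky epoxidation with dimethylsulfoxonium methylide (trimethylsulfoxonium iodide, NaH, DMSO), which forms the new C–C bond reversibly and therefore equatorially, would give the spiro-epoxide (1R,5S,8S,10S)-10,14-epoxy-8-[(4-methoxybenzyl)oxy]guaia-3,6-diene F8 with the oxygen axial on the β-face. Hydride opening at the methylene carbon (LiBHEt3, THF, 0 °C) would then give 17.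

Step 17. Oxygen transfer may show poor facial selectivity, that is, the peracid may attack the β-face of the cyclopentene. The fallback sets out from 23 and comes back at 24. If electrophiles prefer the β-face, bromohydrin formation (N-bromosuccinimide, THF/H2O, 0 °C) should place the bromonium ion there, and water would open it at the tertiary carbon C-4 from the α-face to give (1R,3S,4S,5S,7R,8R,10S)-3-bromo-4,10-dihydroxyguaian-8-yl 3,4-dimethoxybenzoate F9. Ring closure with DBU (CH2Cl2, 25 °C) by backside displacement of bromide would then give the 3α,4α-epoxide 24.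

**Further compounds**

F1 | step 9 | 3-chloro-3-[(2Z)-3-iodobut-2-en-1-yl]pentane-2,4-dione | CC(=O)C(Cl)(C/C=C(C)\I)C(C)=O
F2 | step 9 | (Z)-3-chloro-6-iodohept-5-en-2-one (racemic) | CC(=O)C(Cl)C/C=C(C)\I
F3 | step 9 | (5Z,7E,9E)-3-chloro-10-[(4-methoxybenzyl)oxy]-6-methyl-9-(propan-2-yl)deca-5,7,9-trien-2-one (racemic) | CC(=O)C(Cl)C/C=C(C)\C=C\C(C(C)C)=C\OCc1ccc(OC)cc1
F4 | step 9 | ent-16, (1S,5R,8R)-8-[(4-methoxybenzyl)oxy]-14-norguaia-3,6-dien-10-one | COc1ccc(CO[C@@H]2CC(=O)[C@H]3CC=C(C)[C@@H]3C=C2C(C)C)cc1
F5 | step 9 | ent-17, (1S,5R,8R,10R)-8-[(4-methoxybenzyl)oxy]guaia-3,6-dien-10-ol | COc1ccc(CO[C@@H]2C[C@@](C)(O)[C@H]3CC=C(C)[C@@H]3C=C2C(C)C)cc1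
F6 | step 9 | ent-18, (1S,5R,8R,10R)-guaia-3,6-diene-8,10-diol | O[C@@H]1C[C@@](C)(O)[C@H]2CC=C(C)[C@@H]2C=C1C(C)C
F7 | step 9 | acetate of ent-18, (1S,5R,8R,10R)-10-hydroxyguaia-3,6-dien-8-yl acetate | CC(=O)O[C@@H]1C[C@@](C)(O)[C@H]2CC=C(C)[C@@H]2C=C1C(C)C
F8 | step 11 | (1R,5S,8S,10S)-10,14-epoxy-8-[(4-methoxybenzyl)oxy]guaia-3,6-diene | COc1ccc(CO[C@H]2C[C@@]4(CO4)[C@@H]3CC=C(C)[C@H]3C=C2C(C)C)cc1
F9 | step 17 | (1R,3S,4S,5S,7R,8R,10S)-3-bromo-4,10-dihydroxyguaian-8-yl 3,4-dimethoxybenzoate | COc1ccc(C(=O)O[C@@H]2C[C@](C)(O)[C@@H]3C[C@H](Br)[C@@](C)(O)[C@H]3C[C@@H]2C(C)C)cc1OC
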